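**Plan**
- Cuts: first the four C–Br bonds at C3–C6 of ring A (C1 bears OH, C2 the aryloxy oxygen) together with the aromaticity of ring A, then the C2–O ether bond.
- Enabling feature: on ring A only C1 and C2 carry oxygen, and C3, C4, C5 and C6 all carry bromine, each ortho or para to one of the two oxygens. Ring A is therefore the perbrominated phenol form of a 2-aryloxycyclohex-2-enone and poses no regiochemical question of its own.
- Forward: both six-membered rings are bought (cyclohexenone for ring A, 2,4-dibromophenol for ring B). The sequence is epoxidation, ether formation at an sp3 carbon by epoxide opening and dehydration, then one-pot aromatisation with fourfold bromination; no ring is closed.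
- Stereochemistry: the target is achiral. The stereocentres of the epoxide and of the transient intermediates are racemic and are all erased.

Key step: step 3

Assumption: ring A keeps one numbering throughout (C1 carbonyl or C–OH, C2 C–OAr, C6 the free alpha carbon); chiral intermediates are racemic and their SMILES show one enantiomer with the correct relative configuration.

Step 1
Reactants: 1 cyclohex-2-en-1-one
Product: 2 (±)-7-oxabicyclo[4.1.0]heptan-2-one (2,3-epoxycyclohexan-1-one)
Conditions: 30% aq H2O2, NaOH (cat.), MeOH, 0–10 °C
Reagents that add atoms: hydrogen peroxide, OO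
Why: Weitz–Scheffer nucleophilic epoxidation: hydroperoxide adds to C3 of the enone and the resulting enolate closes on the O–O bond, the three-membered ring can only be cis-fused, and with no chiral influence 2 forms as a racemate.

Step 2
Reactants: 2 (±)-7-oxabicyclo[4.1.0]heptan-2-one; 3 2,4-dibromophenol
Product: 5 2-(2,4-dibromophenoxy)cyclohex-2-en-1-one, via trans-hydroxy ketone 4 (not isolated)
Conditions: KH (0.3 equiv), THF–DMPU, reflux
Reagents that add atoms: none
Why: Aryloxide opening of an alpha,beta-epoxy ketone followed by E1cB dehydration, a known entry to 2-aryloxy enones: the phenoxide of 3 attacks the carbonyl-activated C2 in an SN2 manner with inversion (hence trans-4), the acidic C2–H then allows loss of the C3 hydroxide, which regenerates phenoxide from 3, and both stereocentres vanish in 5.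

Step 3
Reactants: 5 2-(2,4-dibromophenoxy)cyclohex-2-en-1-one
Product: 9 3,4,5,6-tetrabromo-2-(2,4-dibromophenoxy)phenol, via 6-bromo enone 6 (not isolated), via 2-aryloxyphenol 7 (not isolated), via 4,6-dibromophenol 8 (not isolated)
Conditions: Br2 (3.1 equiv), dry AcOH, 20 → 60 °C; then FeBr3 (10 mol %), Br2 (2.2 equiv, slow addition), 80 °C; aq NaHSO3 work-up
Reagents that add atoms: bromine, BrBr
Why: Proposed new method: HBr-catalysed enolisation of 5 toward C6, bromination to 6, loss of HBr and tautomerisation deliver phenol 7, and any bromine that enters earlier at C3 by addition–elimination across the C2=C3 enol ether bond merely anticipates one that the target needs, so the possible orders of events converge. The new hydroxyl sends bromine quickly to C4 and C6 (8), after which the ether oxygen directs it para to C5 and ortho to C3, these two slower entries being helped by FeBr3, by heat and by the phenol-specific path of ipso attack at C4 or C6 followed by a 1,2-bromine shift. The closest known reaction types are the bromine-mediated dehydrogenation of cyclohexenones to bromophenols and the exhaustive bromination of catechol and guaiacol to their tetrabromides, and the untested part is their merger in one flask on a 2-aryloxy enone. No ring closes and no stereocentre remains, since the centre of 6 is lost on aromatisation. The step needs ring A to react ahead of C5' and C6' of ring B, which the substrate secures because each of C3–C6 is ortho or para to an oxygen donor and the hydroxyl draws the electrophile to ring A, whereas C6' is meta to two bromines, C5' is meta to the ether oxygen and that oxygen is shared with an ever more electron-poor ring A. Metering the second bromine charge, tempering FeBr3 with AcOH and excluding water (which would hydrolyse the enol ether or ipso-brominated ring A) guard this margin, and bisulfite strips any bromine parked reversibly on an ipso carbon of the finished phenol.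

**Compound list**
1 | cyclohex-2-en-1-one | O=C1CCCC=C1 | starting material
2 | (±)-7-oxabicyclo[4.1.0]heptan-2-one (2,3-epoxycyclohexan-1-one, cis-fused) | O=C1CCC[C@@H]2O[C@H]12 | intermediate
3 | 2,4-dibromophenol | Oc1ccc(Br)cc1Br | starting material
4 | (±)-trans-2-(2,4-dibromophenoxy)-3-hydroxycyclohexan-1-one (not isolated) | O=C1CCC[C@H](O)[C@H]1Oc1ccc(Br)cc1Br | intermediate
5 | 2-(2,4-dibromophenoxy)cyclohex-2-en-1-one | O=C1CCCC=C1Oc1ccc(Br)cc1Br | intermediate
6 | (±)-6-bromo-2-(2,4-dibromophenoxy)cyclohex-2-en-1-one (not isolated) | O=C1[C@H](Br)CCC=C1Oc1ccc(Br)cc1Br | intermediate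
7 | 2-(2,4-dibromophenoxy)phenol (not isolated) | Oc1ccccc1Oc1ccc(Br)cc1Br | intermediate
8 | 4,6-dibromo-2-(2,4-dibromophenoxy)phenol (not isolated) | Oc1c(Br)cc(Br)cc1Oc1ccc(Br)cc1Br | intermediate
9 | 3,4,5,6-tetrabromo-2-(2,4-dibromophenoxy)phenol | Oc1c(Br)c(Br)c(Br)c(Br)c1Oc1ccc(Br)cc1Br | target

Total step count: 3. Longest linear sequence: 3 steps (1 → 2 → 5 → 9).

**Steps most likely to fail**

1. Step 3 goes beyond known chemistry.
   - The last ring A substitution takes place at a carbon crowded by neighbouring substituents. It may be slow enough that bromination spills over to ring B.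
   - The sequence may stall before all four bromines are in, or ipso attack at C2 may cleave the ether.
   - The fallback uses known chemistry only, sets out from 3 and returns at 9. It buys in the two bromines meta to the hydroxyl instead of installing them.
   - Phenol 3 displaces fluoride from commercial 3,5-dibromo-2-fluorobenzaldehyde (O=Cc1cc(Br)cc(Br)c1F) in an SNAr reaction activated by the ortho formyl group (K2CO3, DMF, 100 °C). This should give 3,5-dibromo-2-(2,4-dibromophenoxy)benzaldehyde F1.
   - Baeyer–Villiger oxidation with mCPBA in CH2Cl2 should give 3,5-dibromo-2-(2,4-dibromophenoxy)phenyl formate F2, and methanolysis (K2CO3, MeOH) 3,5-dibromo-2-(2,4-dibromophenoxy)phenol F3.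
   - Br2 (2.1 equiv) in AcOH at room temperature then fills C4 and C6. These are para and ortho to the hydroxyl, so no Lewis acid is needed, ring B has no chance to compete, and 9 results.

2. Step 2.
   - The weakly nucleophilic, ortho-hindered phenoxide may open the epoxide so slowly that base-induced isomerisation and self-condensation of the epoxy ketone take over. Dehydration may also lag behind the opening.
   - The fallback sets out from 3 and returns at 5. It makes the ether at the saturated ketone level and adds the unsaturation afterwards.
   - Phenol 3 is alkylated with commercial 2-chlorocyclohexan-1-one (K2CO3, KI cat., acetone, reflux) to 2-(2,4-dibromophenoxy)cyclohexan-1-one F4.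
   - Equilibrating deprotonation (KH, THF) favours the enolate toward the more acidic, aryloxy-bearing C2. PhSeBr at −78 °C traps it as 2-(2,4-dibromophenoxy)-2-(phenylselanyl)cyclohexan-1-one F5.
   - H2O2–pyridine in CH2Cl2 at 0 °C triggers selenoxide syn-elimination. Only the C3 hydrogens are available for it, so 5 should result.

3. Step 1.
   - Hydroxide, methoxide or hydroperoxide may attack the product further (epoxide opening, oxidative ring cleavage). The small, volatile, water-soluble product may also be lost on isolation.
   - The fallback sets out from 1 and returns at 2. It replaces nucleophilic epoxidation of the enone by electrophilic epoxidation of the allylic alcohol.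
   - Luche reduction (NaBH4, CeCl3·7H2O, MeOH, 0 °C) should give cyclohex-2-en-1-ol F6.
   - Hydroxyl-directed epoxidation with mCPBA (CH2Cl2, 0 °C) should give cis-2,3-epoxycyclohexan-1-ol F7, and Dess–Martin oxidation (CH2Cl2, room temperature) returns 2.

Further compounds
F1 | step 3 | 3,5-dibromo-2-(2,4-dibromophenoxy)benzaldehyde | O=Cc1cc(Br)cc(Br)c1Oc1ccc(Br)cc1Br
F2 | step 3 | 3,5-dibromo-2-(2,4-dibromophenoxy)phenyl formate | O=COc1cc(Br)cc(Br)c1Oc1ccc(Br)cc1Br
F3 | step 3 | 3,5-dibromo-2-(2,4-dibromophenoxy)phenol | Oc1cc(Br)cc(Br)c1Oc1ccc(Br)cc1Br
F4 | step 2 | (±)-2-(2,4-dibromophenoxy)cyclohexan-1-one | O=C1CCCC[C@H]1Oc1ccc(Br)cc1Br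
F5 | step 2 | (±)-2-(2,4-dibromophenoxy)-2-(phenylselanyl)cyclohexan-1-one | O=C1CCCC[C@]1([Se]c1ccccc1)Oc1ccc(Br)cc1Br
F6 | step 1 | (±)-cyclohex-2-en-1-ol | O[C@@H]1CCCC=C1
F7 | step 1 | (±)-cis-2,3-epoxycyclohexan-1-ol | O[C@@H]1CCC[C@@H]2O[C@H]12
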